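**Plan**

Retrosynthesis: the first cuts are the C2–C3 bond (propenyl unit plus C2 aldehyde), the C5–O angelate ester, C11=C13 and the C12–O6 lactone bond. The trans C1/C5 diol is then traced to a C1=C5 enoate and the C8 carbinol to a ketone, and the C9–C10 ring bond is cut by a retro-Claisen shift. The resulting oxolane is cut at C1–C5 (aldehyde plus vinylalane) and C7–C11 (allylation).
Enabling feature: in the carbocycle C1–C5–C6–C7–C8–C9–C10 the only CH2 (C9) lies between the C8 carbinol and the methyl-bearing C10, and the oxygenated C1–C5 bond follows C10. This is the O=C8–C9H2–C10H–C1=C5 array of a cyclohept-4-enone, the [3,3] product of a 2-methylene-5-alkenyloxolane whose ring is O, C5, C6, C7, C8.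
Forward order: the pool butyrolactone (C5–C8) is allylated, opened, extended at C5 and reclosed as a new γ-lactone on O5. Methylenation gives the oxolane enol ether and ring expansion gives the cycloheptenone. A transient C1/C5 epoxide follows, then the γ-lactone on O6, its α-methylene group, the angelate and last the crotonoyl chain.
Stereochemistry: C6 comes from (R)-3-hydroxybutyrolactone and C7 from trans alkylation of its dianion. A temporary C5 carbinol is set by Felkin–Anh addition and relayed to C10 in the suprafacial shift. C8 is set by hydride attack anti to the allyl group, C1 by epoxidation guided by the 6-OH, and C5 by invertive epoxide opening.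

Key step: step 7

Numbering and faces: target numbering is used throughout. The ring carbons are C1 (OH, acyl), C5, C6, C7, C8, C9 and C10 (CH3 = C14). The side chain is C2, C3=C4, C15, and the lactone carbons are C11, C12 and C13. The ring is drawn flat with C1→C5→C6→C7→C8→C9→C10 clockwise; β points towards the viewer and α away. The target is 1α-OH, 5β-O-angeloyl, 6α-O, 7β-C11, 8β-OH, 10α-CH3, which is (1S,5S,6R,7S,8S,10S).
Assumption: 1, 8, 31 and isomerically pure 36 are taken as purchasable. The anomers of 23, the C11 epimers of 27 and the C2 epimers of 38 are carried on as mixtures because these centres are erased later.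

**Route**

Step 1
Reactants: 1 (R)-3-hydroxy-γ-butyrolactone; 2 allyl bromide
Product: 4 (3R,4R)-3-allyl-4-hydroxyoxolan-2-one (trans), via dilithio dianion 3 (not isolated)
Conditions: LDA (2.2 equiv), THF, −78 °C; then 2, −78 → −30 °C
Reagents that add atoms: none
Why: Fráter–Seebach-type alkylation of the alkoxide/enolate dianion, in which the electrophile enters anti to the C6 lithium alkoxide and so sets C7 trans to C6 (7β-allyl, 6α-OH).

Step 2
Reactants: 4 (3R,4R)-3-allyl-4-hydroxyoxolan-2-one
Product: 5 (3R,4R)-3-allyl-4-(tert-butyldimethylsilyloxy)oxolan-2-one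
Conditions: TBSCl, imidazole, DMF, rt
Reagents that add atoms: tert-butyldimethylsilyl chloride CC(C)(C)[Si](C)(C)Cl
Why: Standard silylation of a secondary alcohol, and the bulky non-chelating ether later steers the addition to the aldehyde.

Step 3
Reactants: 5 (3R,4R)-3-allyl-4-(tert-butyldimethylsilyloxy)oxolan-2-one
Product: 6 (2R)-2-[(1R)-1-(tert-butyldimethylsilyloxy)-2-hydroxyethyl]-N-methoxy-N-methylpent-4-enamide
Conditions: MeNH(OMe)·HCl, AlMe3, CH2Cl2, 0 °C → rt
Reagents that add atoms: N,O-dimethylhydroxylamine hydrochloride CNOC.Cl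
Why: Weinreb aminolysis of a γ-lactone with the aluminium amide stops at the open hydroxy amide and touches no stereocentre, and the product is oxidised at once to forestall relactonisation.

Step 4
Reactants: 6 hydroxy Weinreb amide
Product: 7 (2R)-2-[(1R)-1-(tert-butyldimethylsilyloxy)-2-oxoethyl]-N-methoxy-N-methylpent-4-enamide
Conditions: DMP, CH2Cl2, 0 °C → rt
Reagents that add atoms: none
Why: Dess–Martin oxidation runs close to neutrality, so the α-silyloxy aldehyde should form without epimerisation at C6 or β-elimination.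

Step 5
Reactants: 7 α-silyloxy aldehyde; 8 tert-butyl but-2-ynoate
Product: 11 tert-butyl (Z)-2-[(2S,3R,4R)-4-allyl-3-(tert-butyldimethylsilyloxy)-5-oxooxolan-2-yl]but-2-enoate (all-trans γ-lactone), via vinylalane 9 (not isolated), via aldol adduct 10 (not isolated)
Conditions: DIBAL-H, HMPA, THF, 0 °C, then 8; then 7, −78 → −20 °C; crude 10: PPTS (cat.), toluene, 60 °C
Reagents that add atoms: none
Why: Syn-hydroalumination of the ynoate places aluminium on C1 and leaves the methyl group cis to the ester, the vinylalane adds to the aldehyde (vinylalumination, a Morita–Baylis–Hillman-type aldol) under polar Felkin–Anh control to give the 5,6-anti carbinol (5S), and mild acid then closes the γ-lactone by acyl substitution at the Weinreb amide.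

Step 6
Reactants: 11 all-trans γ-lactone
Product: 12 tert-butyl (Z)-2-[(2S,3R,4R)-4-allyl-3-(tert-butyldimethylsilyloxy)-5-methylideneoxolan-2-yl]but-2-enoate
Conditions: Tebbe reagent (1.1 equiv), pyridine, THF–toluene, −40 → 0 °C; aq. NaOH quench, basic alumina, used at once
Reagents that add atoms: Tebbe reagent C[Al](C)C[Ti](Cl)(C1C=CC=C1)C1C=CC=C1
Why: In the Tebbe methylenation the titanium methylidene should engage the open γ-lactone carbonyl much faster than the conjugated, doubly flanked tert-butyl ester, and the basic medium preserves the exocyclic enol ether that brings in C9.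

Step 7
Reactants: 12 2-methylene-5-alkenyloxolane
Product: 13 tert-butyl 7β-allyl-6α-(tert-butyldimethylsilyloxy)-10α-methyl-8-oxocyclohept-1(5)-ene-1-carboxylate
Conditions: toluene (degassed), BHT (cat.), base-washed sealed tube, 150 °C
Reagents that add atoms: none
Why: This is a thermal aliphatic Claisen rearrangement: in the cyclic allyl vinyl ether C9=C8–O–C5–C1=C10 the C9–C10 σ bond forms while the C5–O bond breaks in one concerted suprafacial [3,3] shift, so the ring oxygen becomes the C8 ketone and the alkene moves to C1=C5. The closest known reaction type is the Claisen ring expansion of 2-methylene-5-vinyltetrahydrofurans, made by lactone methylenation, to cyclohept-4-enones. The seven-membered ring closes by two-carbon enlargement of the oxolane through a bridged, chair-like six-centre array of 8-oxabicyclo[3.2.1]octane topology (C6 pseudo-axial on C5, the C6–C7 bridge tying C5 to C8) and not by end-to-end cyclisation, and this bridge admits only the cis ring alkene. C10 is the only new stereocentre and is controlled by the C5 carbinol centre together with the fixed alkene geometry: C9 must bond to the face of the allyl unit from which oxygen departs, C6 must end cis to C10, and the methyl group lies trans to C5 (pseudo-equatorial), which turns (5S) into the 10α-methyl (10S) centre as C5 becomes sp2, while C6 and C7 are untouched. The step needs periselectivity over the Cope shift of the C9=C8–C7–C11–C12=C diene and over migration of the exocyclic double bond into the ring; the first is secured by the lower barrier of the oxygen-containing shift (C=O formation, acceptor on C1) and the second by acid-free, base-washed equipment.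

Step 8
Reactants: 13 cyclohept-4-enone
Product: 14 tert-butyl 7β-allyl-6α-(tert-butyldimethylsilyloxy)-8β-hydroxy-10α-methylcyclohept-1(5)-ene-1-carboxylate
Conditions: L-Selectride, THF, −78 °C
Reagents that add atoms: none
Why: In this diastereoselective ketone reduction the bulky trialkylborohydride should attack C8 from the α face, anti to the adjacent 7β-allyl group (equatorial attack), to set the 8β-alcohol, and the hindered enoate is left alone at −78 °C.

Step 9
Reactants: 14 8β-alcohol
Product: 15 tert-butyl 7β-allyl-6α-(tert-butyldimethylsilyloxy)-10α-methyl-8β-(triisopropylsilyloxy)cyclohept-1(5)-ene-1-carboxylate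
Conditions: TIPSOTf, 2,6-lutidine, CH2Cl2, 0 °C
Reagents that add atoms: triisopropylsilyl triflate CC(C)[Si](C(C)C)(C(C)C)OS(=O)(=O)C(F)(F)F
Why: Silylation with the triflate overcomes the hindrance at C8, and TIPS is chosen because its oxygen is a poor transannular nucleophile towards C5 in the later epoxide opening, it is inert to ozone and it outlasts TBS in acid.

Step 10
Reactants: 15 bis-silyl ether
Product: 16 tert-butyl 7β-allyl-6α-hydroxy-10α-methyl-8β-(triisopropylsilyloxy)cyclohept-1(5)-ene-1-carboxylate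
Conditions: CSA (cat.), MeOH–CH2Cl2, 0 °C → rt
Reagents that add atoms: none
Why: Acid-catalysed methanolysis distinguishes silyl ethers by bulk, so the secondary TBS ether should leave well before the secondary TIPS ether, and the tert-butyl ester tolerates catalytic CSA.

Step 11
Reactants: 16 γ-hydroxy enoate
Product: 17 tert-butyl 7β-allyl-1α,5α-epoxy-6α-hydroxy-10α-methyl-8β-(triisopropylsilyloxy)cycloheptane-1-carboxylate (glycidic ester)
Conditions: t-BuOOH, n-BuLi, THF, −78 → 0 °C
Reagents that add atoms: tert-butyl hydroperoxide CC(C)(C)OO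
Why: Weitz–Scheffer-type nucleophilic epoxidation with lithium tert-butyl peroxide attacks only the electron-poor C1=C5 bond and leaves the allyl group alone, and binding of the lithium peroxide to the free 6α-hydroxyl should deliver oxygen to the α face, which sets C1.

Step 12
Reactants: 17 glycidic ester
Product: 18 tert-butyl 7β-allyl-1α,5β,6α-trihydroxy-10α-methyl-8β-(triisopropylsilyloxy)cycloheptane-1-carboxylate
Conditions: HClO4 (cat.), THF–H2O, rt → 40 °C
Reagents that add atoms: water O
Why: In this acid-catalysed SN2-type hydrolysis of a glycidic ester the carbonyl group disfavours charge build-up at C1, so water should attack C5 from the β face anti to the epoxide oxygen, inverting C5 and leaving the C1–O bond intact.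

Step 13
Reactants: 18 triol ester
Product: 19 7β-allyl-1β-(hydroxymethyl)-10α-methyl-8β-(triisopropylsilyloxy)cycloheptane-1α,5β,6α-triol
Conditions: LiAlH4, THF, 0 °C → rt
Reagents that add atoms: none
Why: LiAlH4 reduction of the α-hydroxy tert-butyl ester gives the C2 primary alcohol, and the alkene, the TIPS ether and all stereocentres are inert to hydride.

Step 14
Reactants: 19 tetraol
Product: 20 7β-allyl-1β-(tert-butyldimethylsilyloxymethyl)-10α-methyl-8β-(triisopropylsilyloxy)cycloheptane-1α,5β,6α-triol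
Conditions: TBSCl, imidazole, CH2Cl2, 0 °C
Reagents that add atoms: tert-butyldimethylsilyl chloride CC(C)(C)[Si](C)(C)Cl
Why: This silylation is selective on steric grounds, since only the primary hydroxyl should react at 0 °C beside two hindered secondary alcohols and one tertiary alcohol.

Step 15
Reactants: 20 triol
Product: 23 6,12-lactol (C12 hemiacetal on O6; 1α,5β-diol; 8β-OTIPS; 2-OTBS), via ozonide 21 (not isolated), via hydroxy aldehyde 22 (not isolated)
Conditions: O3, CH2Cl2, −78 °C; PPh3, −78 °C → rt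
Reagents that add atoms: ozone [O-][O+]=O
Why: Ozonolysis with reductive work-up cleaves the only alkene without touching the vicinal triol that a periodate-based cleavage would destroy, and the C12 aldehyde is trapped by the 6α-hydroxyl as the five-membered lactol.

Step 16
Reactants: 23 lactol
Product: 24 trans-fused 6,12-γ-lactone (1α,5β-diol; 8β-OTIPS; 2-OTBS)
Conditions: Ag2CO3/Celite, toluene, reflux
Reagents that add atoms: none
Why: The Fétizon oxidation takes lactols to lactones much faster than it attacks hindered secondary alcohols and does not cleave the C1/C5 glycol.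

Step 17
Reactants: 24 lactone diol
Product: 25 1α,5β-bis(trimethylsilyl) ether of lactone 24
Conditions: TMSOTf, 2,6-lutidine, CH2Cl2, −78 → 0 °C
Reagents that add atoms: trimethylsilyl triflate C[Si](C)(C)OS(=O)(=O)C(F)(F)F
Why: Exhaustive silylation with the triflate also covers the tertiary C1 hydroxyl, so the enolate chemistry of the next step meets no acidic proton or neighbouring alkoxide.

Step 18
Reactants: 25 bis-TMS lactone
Product: 27 11-(dimethylaminomethyl) lactone (Mannich base; C11 epimers), via lithium enolate 26 (not isolated)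
Conditions: LDA, THF, −78 °C; CH2=NMe2+ I−, −78 °C → rt
Reagents that add atoms: Eschenmoser's salt C[N+](C)=C.[I-]
Why: Mannich-type aminomethylation of the lactone enolate with Eschenmoser's salt brings in C13, and no leaving group sits β to the carbonyl, so elimination cannot compete.

Step 19
Reactants: 27 Mannich base
Product: 30 α-methylene-γ-lactone with free 1α- and 5β-hydroxyls (8β-OTIPS; 2-OTBS), via ammonium iodide 28 (not isolated), via bis-TMS methylene lactone 29 (not isolated)
Conditions: MeI, THF, rt; aq. NaHCO3, CH2Cl2, rt; then citric acid (cat.), MeOH, rt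
Reagents that add atoms: none
Why: Quaternisation and mild Hofmann-type (E1cB) elimination give the exocyclic C11=C13 alkene, and brief acid methanolysis removes the two labile TMS ethers while the primary TBS and secondary TIPS ethers stay.

Step 20
Reactants: 30 diol lactone; 31 angelic acid
Product: 33 5β-angelate of 30, via mixed anhydride 32 (not isolated)
Conditions: 31, 2,4,6-Cl3C6H2COCl, Et3N, toluene, rt; then 30, 80 °C (no DMAP)
Reagents that add atoms: none
Why: Yamaguchi-type mixed-anhydride esterification without a nucleophilic catalyst acylates the secondary C5 hydroxyl in preference to the tertiary C1 hydroxyl and avoids the addition–elimination path that turns angelate into tiglate.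

Step 21
Reactants: 33 angelate
Product: 34 5β-angelate with free C2 primary alcohol (8β-OTIPS kept)
Conditions: HF·pyridine, pyridine, THF, 0 °C
Reagents that add atoms: none
Why: Buffered fluoride desilylation removes the primary TBS ether well before the hindered secondary TIPS ether, and the weakly acidic medium suppresses acyl migration and Michael addition to the methylene lactone.

Step 22
Reactants: 34 primary alcohol
Product: 35 5β-angelate with C2 aldehyde (tertiary α-hydroxy aldehyde)
Conditions: DMP, CH2Cl2, rt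
Reagents that add atoms: none
Why: Dess–Martin oxidation of the primary alcohol of a primary/tertiary 1,2-diol stops at the α-hydroxy aldehyde under near-neutral conditions that spare the angelate and the methylene lactone.

Step 23
Reactants: 35 α-hydroxy aldehyde; 36 (E)-1-bromoprop-1-ene
Product: 38 C2 allylic alcohol (C2 epimers; E-propenyl), via propenylchromium 37 (not isolated)
Conditions: CrCl2 (excess), NiCl2 (cat.), DMF, rt
Reagents that add atoms: none
Why: In the Nozaki–Hiyama–Kishi alkenylation the alkenylchromium(III) reagent forms with retention of the E geometry and adds chemoselectively to the aldehyde beside the lactone, the esters and the free tertiary hydroxyl.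

Step 24
Reactants: 38 allylic alcohol
Product: 39 8-O-TIPS ether of the target (C2 enone)
Conditions: DMP, CH2Cl2, 0 °C → rt
Reagents that add atoms: none
Why: Dess–Martin oxidation of the secondary allylic alcohol gives the (E)-crotonoyl ketone, merges both C2 epimers and leaves the tertiary C1 hydroxyl alone.

Step 25
Reactants: 39 TIPS ether
Product: 40 target CNP0206014.2
Conditions: HF·pyridine, THF, 0 °C → rt
Reagents that add atoms: none
Why: Fluoride-mediated desilylation under weakly acidic conditions frees the 8β-hydroxyl without base-induced acyl migration, retro-aldol cleavage or conjugate addition.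

**Compound list**

1 | (R)-3-hydroxy-γ-butyrolactone | O=C1C[C@@H](O)CO1 | starting material
2 | allyl bromide | C=CCBr | starting material
3 | dilithio dianion of 1 | [Li]O[C@H]1COC(O[Li])=C1 | intermediate
4 | (3R,4R)-3-allyl-4-hydroxyoxolan-2-one | O=C1[C@H](CC=C)[C@@H](O)CO1 | intermediate
5 | (3R,4R)-3-allyl-4-(tert-butyldimethylsilyloxy)oxolan-2-one | O=C1[C@H](CC=C)[C@@H](O[Si](C)(C)C(C)(C)C)CO1 | intermediate
6 | (2R)-2-[(1R)-1-(tert-butyldimethylsilyloxy)-2-hydroxyethyl]-N-methoxy-N-methylpent-4-enamide | OC[C@H](O[Si](C)(C)C(C)(C)C)[C@@H](CC=C)C(=O)N(C)OC | intermediate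
7 | (2R)-2-[(1R)-1-(tert-butyldimethylsilyloxy)-2-oxoethyl]-N-methoxy-N-methylpent-4-enamide | O=C[C@H](O[Si](C)(C)C(C)(C)C)[C@@H](CC=C)C(=O)N(C)OC | intermediate
8 | tert-butyl but-2-ynoate | CC#CC(=O)OC(C)(C)C | starting material
9 | diisobutyl[(E)-1-(tert-butoxycarbonyl)prop-1-enyl]aluminium (CH3 cis to the ester) | C/C=C(/[Al](CC(C)C)CC(C)C)C(=O)OC(C)(C)C | intermediate
10 | tert-butyl (Z)-2-[(1S,2R,3R)-2-(tert-butyldimethylsilyloxy)-1-hydroxy-3-[methoxy(methyl)carbamoyl]hex-5-enyl]but-2-enoate | CON(C)C(=O)[C@H](CC=C)[C@@H](O[Si](C)(C)C(C)(C)C)[C@@H](O)/C(=C/C)C(=O)OC(C)(C)C | intermediate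
11 | tert-butyl (Z)-2-[(2S,3R,4R)-4-allyl-3-(tert-butyldimethylsilyloxy)-5-oxooxolan-2-yl]but-2-enoate | O=C1O[C@@H](/C(=C/C)C(=O)OC(C)(C)C)[C@H](O[Si](C)(C)C(C)(C)C)[C@H]1CC=C | intermediate
12 | tert-butyl (Z)-2-[(2S,3R,4R)-4-allyl-3-(tert-butyldimethylsilyloxy)-5-methylideneoxolan-2-yl]but-2-enoate | C=C1O[C@@H](/C(=C/C)C(=O)OC(C)(C)C)[C@H](O[Si](C)(C)C(C)(C)C)[C@H]1CC=C | intermediate
13 | tert-butyl 7β-allyl-6α-(TBSO)-10α-methyl-8-oxocyclohept-1(5)-ene-1-carboxylate | O=C1C[C@H](C)C(C(=O)OC(C)(C)C)=C[C@H](O[Si](C)(C)C(C)(C)C)[C@H]1CC=C | intermediate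
14 | 8β-alcohol of 13 | O[C@H]1C[C@H](C)C(C(=O)OC(C)(C)C)=C[C@H](O[Si](C)(C)C(C)(C)C)[C@H]1CC=C | intermediate
15 | 8β-O-TIPS, 6α-O-TBS enoate | CC(C)[Si](C(C)C)(C(C)C)O[C@H]1C[C@H](C)C(C(=O)OC(C)(C)C)=C[C@H](O[Si](C)(C)C(C)(C)C)[C@H]1CC=C | intermediate
16 | 8β-O-TIPS, 6α-hydroxy enoate | CC(C)[Si](C(C)C)(C(C)C)O[C@H]1C[C@H](C)C(C(=O)OC(C)(C)C)=C[C@H](O)[C@H]1CC=C | intermediate
17 | 1α,5α-epoxy-6α-hydroxy glycidic tert-butyl ester (8β-OTIPS) | CC(C)[Si](C(C)C)(C(C)C)O[C@H]1C[C@H](C)[C@]2(C(=O)OC(C)(C)C)O[C@@H]2[C@H](O)[C@H]1CC=C | intermediate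
18 | 1α,5β,6α-triol tert-butyl ester (8β-OTIPS) | CC(C)[Si](C(C)C)(C(C)C)O[C@H]1C[C@H](C)[C@@](O)(C(=O)OC(C)(C)C)[C@@H](O)[C@H](O)[C@H]1CC=C | intermediate
19 | 1β-hydroxymethyl 1α,5β,6α-triol (tetraol, 8β-OTIPS) | CC(C)[Si](C(C)C)(C(C)C)O[C@H]1C[C@H](C)[C@@](O)(CO)[C@@H](O)[C@H](O)[C@H]1CC=C | intermediate
20 | 2-O-TBS 1α,5β,6α-triol (8β-OTIPS, 7β-allyl) | CC(C)[Si](C(C)C)(C(C)C)O[C@H]1C[C@H](C)[C@@](O)(CO[Si](C)(C)C(C)(C)C)[C@@H](O)[C@H](O)[C@H]1CC=C | intermediate
21 | 1,2,4-trioxolane (ozonide) of 20 | CC(C)[Si](C(C)C)(C(C)C)O[C@H]1C[C@H](C)[C@@](O)(CO[Si](C)(C)C(C)(C)C)[C@@H](O)[C@H](O)[C@H]1CC2OCOO2 | intermediate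
22 | C12 aldehyde (open hydroxy aldehyde) | CC(C)[Si](C(C)C)(C(C)C)O[C@H]1C[C@H](C)[C@@](O)(CO[Si](C)(C)C(C)(C)C)[C@@H](O)[C@H](O)[C@H]1CC=O | intermediate
23 | 6,12-lactol (anomers) | C1C(O)O[C@@H]2[C@@H]1[C@@H](O[Si](C(C)C)(C(C)C)C(C)C)C[C@H](C)[C@@](O)(CO[Si](C)(C)C(C)(C)C)[C@H]2O | intermediate
24 | trans-fused 6,12-γ-lactone 1α,5β-diol | C1C(=O)O[C@@H]2[C@@H]1[C@@H](O[Si](C(C)C)(C(C)C)C(C)C)C[C@H](C)[C@@](O)(CO[Si](C)(C)C(C)(C)C)[C@H]2O | intermediate
25 | 1α,5β-bis-TMS ether of 24 | C1C(=O)O[C@@H]2[C@@H]1[C@@H](O[Si](C(C)C)(C(C)C)C(C)C)C[C@H](C)[C@@](O[Si](C)(C)C)(CO[Si](C)(C)C(C)(C)C)[C@H]2O[Si](C)(C)C | intermediate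
26 | lithium enolate of 25 | C1=C(O[Li])O[C@@H]2[C@@H]1[C@@H](O[Si](C(C)C)(C(C)C)C(C)C)C[C@H](C)[C@@](O[Si](C)(C)C)(CO[Si](C)(C)C(C)(C)C)[C@H]2O[Si](C)(C)C | intermediate
27 | 11-(dimethylaminomethyl) lactone (C11 epimers) | CN(C)CC1C(=O)O[C@@H]2[C@@H]1[C@@H](O[Si](C(C)C)(C(C)C)C(C)C)C[C@H](C)[C@@](O[Si](C)(C)C)(CO[Si](C)(C)C(C)(C)C)[C@H]2O[Si](C)(C)C | intermediate
28 | 11-(trimethylammoniomethyl) lactone iodide | C[N+](C)(C)CC1C(=O)O[C@@H]2[C@@H]1[C@@H](O[Si](C(C)C)(C(C)C)C(C)C)C[C@H](C)[C@@](O[Si](C)(C)C)(CO[Si](C)(C)C(C)(C)C)[C@H]2O[Si](C)(C)C.[I-] | intermediate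
29 | bis-TMS α-methylene lactone | C=C1C(=O)O[C@@H]2[C@@H]1[C@@H](O[Si](C(C)C)(C(C)C)C(C)C)C[C@H](C)[C@@](O[Si](C)(C)C)(CO[Si](C)(C)C(C)(C)C)[C@H]2O[Si](C)(C)C | intermediate
30 | α-methylene-γ-lactone, 1α-OH, 5β-OH, 8β-OTIPS, 2-OTBS | C=C1C(=O)O[C@@H]2[C@@H]1[C@@H](O[Si](C(C)C)(C(C)C)C(C)C)C[C@H](C)[C@@](O)(CO[Si](C)(C)C(C)(C)C)[C@H]2O | intermediate
31 | angelic acid, (Z)-2-methylbut-2-enoic acid | C/C=C(/C)C(=O)O | starting material
32 | angelic 2,4,6-trichlorobenzoic anhydride | C/C=C(/C)C(=O)OC(=O)c1c(Cl)cc(Cl)cc1Cl | intermediate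
33 | 5β-angelate, 2-OTBS, 8β-OTIPS | C=C1C(=O)O[C@@H]2[C@@H]1[C@@H](O[Si](C(C)C)(C(C)C)C(C)C)C[C@H](C)[C@@](O)(CO[Si](C)(C)C(C)(C)C)[C@H]2OC(=O)/C(C)=C\C | intermediate
34 | 5β-angelate, C2 primary alcohol | C=C1C(=O)O[C@@H]2[C@@H]1[C@@H](O[Si](C(C)C)(C(C)C)C(C)C)C[C@H](C)[C@@](O)(CO)[C@H]2OC(=O)/C(C)=C\C | intermediate
35 | 5β-angelate, C2 aldehyde | C=C1C(=O)O[C@@H]2[C@@H]1[C@@H](O[Si](C(C)C)(C(C)C)C(C)C)C[C@H](C)[C@@](O)(C=O)[C@H]2OC(=O)/C(C)=C\C | intermediate
36 | (E)-1-bromoprop-1-ene | C/C=C/Br | starting material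
37 | (E)-prop-1-enylchromium(III) dichloride | C/C=C/[Cr](Cl)Cl | intermediate
38 | C2 allylic alcohol (C2 epimers) | C=C1C(=O)O[C@@H]2[C@@H]1[C@@H](O[Si](C(C)C)(C(C)C)C(C)C)C[C@H](C)[C@@](O)(C(O)/C=C/C)[C@H]2OC(=O)/C(C)=C\C | intermediate
39 | 8-O-TIPS ether of the target | C=C1C(=O)O[C@@H]2[C@@H]1[C@@H](O[Si](C(C)C)(C(C)C)C(C)C)C[C@H](C)[C@@](O)(C(=O)/C=C/C)[C@H]2OC(=O)/C(C)=C\C | intermediate
40 | CNP0206014.2, (1S,5S,6R,7S,8S,10S) | C=C1C(=O)O[C@@H]2[C@@H]1[C@@H](O)C[C@H](C)[C@@](O)(C(=O)/C=C/C)[C@H]2OC(=O)/C(C)=C\C | target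

**Totals:** 25 steps in all; the longest linear sequence is 25 steps (1 → 40).

**Steps most likely to fail**

Risk 1 (step 11). The peroxide may add too slowly to the hindered, α-branched tert-butyl enoate. The facial selectivity may also be poor if binding to the 6α-hydroxyl does not outweigh the steric bias of the ring. The fallback sets out from 16 and returns at 17. It makes the alkene electron-rich and replaces the nucleophilic oxidant by a metal-bound, hydroxyl-directed one. DIBAL-H (CH2Cl2, −78 → 0 °C) should reduce the ester of 16 to the allylic 2,6-diol F1. VO(acac)2/t-BuOOH should then epoxidise only the alkene that is allylic to both hydroxyls, on the face of the ring 6α-OH as is usual for cyclohept-2-enols, to give the 1α,5α-epoxy diol F2; the remote allyl group reacts far more slowly. TEMPO/PhI(OAc)2 in aqueous MeCN should take the primary alcohol alone to the glycidic acid F3. O-tert-butyl-N,N'-diisopropylisourea should esterify F3 to 17.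

Risk 2 (step 12). Opening of the deactivated, hindered epoxide may be so slow that it is overtaken by loss of the tert-butyl ester, loss of a silyl group, or transannular capture at C5. The fallback sets out from 15 and returns at 18, and it builds the trans diol without any epoxide. Copper-catalysed conjugate borylation of 15 (B2pin2, CuCl, NaOt-Bu, DPEphos, MeOH, THF) should add boron to C5 anti to the 6α-silyloxy group and give the 5β-boronate F4. NaBO3 should oxidise F4 with retention to the 5β-hydroxy ester F5. The dianion of F5 (LDA, 2.2 equiv) should be hydroxylated by a Davis oxaziridine anti to the 5β-alkoxide, in the sense of a Fráter–Seebach reaction, to give the 1α,5β-diol 6-O-TBS ester F6. CSA in MeOH should free the 6α-hydroxyl to give 18.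

Risk 3 (step 7). The exocyclic double bond of the isolated enol ether may migrate into the ring, or the enol ether may hydrolyse, faster than the [3,3] shift. Prolonged heating may also cost silanol from the β-silyloxy ketone. The fallback sets out from 11 and returns at 13. It generates the enol ether by selenoxide elimination in the hot basic medium, so that it is consumed as it forms and no titanium reagent or isolation is needed. DIBAL-H (toluene, −78 °C) should give the lactol F7, and Ph3P=CH2 should open it to the hydroxy triene F8. PhSeCl/K2CO3 should close the oxolane again by 5-exo selenoetherification of the C5 hydroxyl onto the C8=C9 vinyl group to give the 2-(phenylselanylmethyl)oxolane F9. NaIO4/NaHCO3 should give the selenoxide F10. Heating F10 with i-Pr2NEt in toluene at 150 °C should release 12 by syn elimination, and 12 should rearrange in place to 13.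

**Further compounds**

F1 | step 11 | allylic 2,6-diol (C1=C5 alkene, 8β-OTIPS) | CC(C)[Si](C(C)C)(C(C)C)O[C@H]1C[C@H](C)C(CO)=C[C@H](O)[C@H]1CC=C
F2 | step 11 | 1α,5α-epoxy 2,6-diol | CC(C)[Si](C(C)C)(C(C)C)O[C@H]1C[C@H](C)[C@]2(CO)O[C@@H]2[C@H](O)[C@H]1CC=C
F3 | step 11 | 1α,5α-epoxy-6α-hydroxy glycidic acid | CC(C)[Si](C(C)C)(C(C)C)O[C@H]1C[C@H](C)[C@]2(C(=O)O)O[C@@H]2[C@H](O)[C@H]1CC=C
F4 | step 12 | 5β-pinacolboronate ester (C1 epimers) | CC(C)[Si](C(C)C)(C(C)C)O[C@H]1C[C@H](C)C(C(=O)OC(C)(C)C)[C@@H](B2OC(C)(C)C(C)(C)O2)[C@H](O[Si](C)(C)C(C)(C)C)[C@H]1CC=C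
F5 | step 12 | 5β-hydroxy ester (C1 epimers) | CC(C)[Si](C(C)C)(C(C)C)O[C@H]1C[C@H](C)C(C(=O)OC(C)(C)C)[C@@H](O)[C@H](O[Si](C)(C)C(C)(C)C)[C@H]1CC=C
F6 | step 12 | 1α,5β-diol 6-O-TBS tert-butyl ester | CC(C)[Si](C(C)C)(C(C)C)O[C@H]1C[C@H](C)[C@@](O)(C(=O)OC(C)(C)C)[C@@H](O)[C@H](O[Si](C)(C)C(C)(C)C)[C@H]1CC=C
F7 | step 7 | lactol of 11 (anomers) | OC1O[C@@H](/C(=C/C)C(=O)OC(C)(C)C)[C@H](O[Si](C)(C)C(C)(C)C)[C@H]1CC=C
F8 | step 7 | hydroxy triene (C8=C9 vinyl, free 5-OH) | C=C[C@H](CC=C)[C@@H](O[Si](C)(C)C(C)(C)C)[C@@H](O)/C(=C/C)C(=O)OC(C)(C)C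
F9 | step 7 | 2-(phenylselanylmethyl)oxolane (C8 epimers) | c1ccccc1[Se]CC2O[C@@H](/C(=C/C)C(=O)OC(C)(C)C)[C@H](O[Si](C)(C)C(C)(C)C)[C@H]2CC=C
F10 | step 7 | selenoxide of F9 | O=[Se](c1ccccc1)CC2O[C@@H](/C(=C/C)C(=O)OC(C)(C)C)[C@H](O[Si](C)(C)C(C)(C)C)[C@H]2CC=C
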